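(The data are simulated on assumed constants, and the scatter is random.)

Amounts first: I compare the target with the starting material lost at each reading and ask how much of the loss stays target.

| flask | starting material | reagent | second substrate | protic impurity | remark | time |
|---|---|---|---|---|---|---|
| south-west | 0.050 M | 0.040 M | 0.070 M | 0.010 M | run made earlier |  |
| north-west | 0.050 M | 0.040 M | 0.11 M | 0.010 M | run made earlier |  |
| south-east | 0.075 M | 0.040 M | 0.050 M | 0.010 M | run made earlier |  |
| flask | 0.050 M | 0.0400 M | 0.0500 M | 0.0100 M |  | 2.5 h |

| run | time / h | target / % | starting material / % |
|---|---|---|---|
| south-west | 0.0833 | 10.6 | 89.6 |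
| south-west | 0.250 | 16.1 | 77.8 |
| south-west | 0.833 | 8.9 | 66.6 |
| south-west | 2.50 | 6.9 | 65.7 |
| north-west | 0.0833 | 10.3 | 88.6 |
| north-west | 0.250 | 14.4 | 78.5 |
| north-west | 0.833 | 7.4 | 75.0 |
| north-west | 2.50 | 7.1 | 72.7 |
| south-east | 0.0833 | 10.8 | 90.2 |
| south-east | 0.250 | 14.6 | 78.5 |
| south-east | 0.833 | 10.2 | 67.6 |
| south-east | 2.50 | 6.5 | 67.5 |

(standard deviation of a reading: 1 percentage point)

- when, up to 2.5 h, the flask holds most target
- the amount of target, in percent of the starting material charged, at that time
- earliest time at which at least nineteen twentieths of that best amount are there
- latest time at which they still are

- the numbers in the tables scatter with a standard deviation of 1 percentage point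

In the south-west run the first reading shows 10.6% target against a loss of 10.4%, level within the scatter. Later the target falls behind. I carry one quantity, the end share, which is target at the last reading divided by starting material lost by then, summed over the earlier runs: 0.218. So target starts level with the loss and ends near that share of it, and the peak lies where the two ends join, near 0.250 h in the south-west readings.

For a bound from above I take the first south-west reading as a pseudo-first-order rate, 1.32 h⁻¹. With c(reagent) held at its charge, that gives a loss of 28.1% at 0.250 h. The south-west run keeps 0.725 of its loss as target then, so I put the flask's peak below 20.4%.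

For a bound from below, the flask has less c(second substrate) than the south-west run, and starting material stops lower with less of it: 65.7% there against 72.7% in the north-west run. So I put the peak above the south-west reading of 16.1%, a reading that carries a scatter of 1 point. At 2.5 h I expect at least 7.48%, the end share of the south-west loss.

The forecast expects 16.5% at 0.28 h, held from 0.2 h to 0.37 h, on the ground that in the flask “its reagent lasts slightly longer”, and this peak stands inside my bracket .

The simulation of the flask gives 17.4% at 0.299 h, with the level asked for held from 0.202 h to 0.434 h. This peak lies inside the bracket .

    second substrate + reagent → second product (k = 0.800 M⁻¹ min⁻¹)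
    target ⇌ isomer of the product (K = 4.20, k = 0.0480 min⁻¹)
    starting material + reagent → target (k = 0.790 M⁻¹ min⁻¹)
    second substrate + protic impurity → quenched substrate (k = 0.530 M⁻¹ min⁻¹)

At 2.5 h the flask has lost 41.0% of its starting material, so the end share gives 8.94% target, and it holds 7.97%. The relaxation half-life of target and isomer of the product, 0.194 h, is short against that time. The neighbouring flask, the same recipe with 0.16 M of reagent, has lost nearly all its starting material by 2.50 h, so the end share gives 21.8%. That flask peaks at 48.4% and ends with 80.7% isomer of the product and 19.3% target.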